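Per hour the feed brings 0.0250 /h of the whole charge into the flask, and I read everything else against that slope.

| setting | eta | zeta | flask |
|---|---|---|---|
| substrate | 29 mM (fed, over 40 h) | 19 mM (fed, over 40 h) | 29 mM (fed, over 40 h) |
| free catalyst | 2.9 mM | 2.9 mM | 2.9 mM |
| remark | the very flask that is asked about, followed so far; the fed solution adds 0.10 times the starting volume | run made earlier; the fed solution adds 0.10 times the starting volume | the fed solution adds 0.10 times the starting volume |
| time |  |  | 4.0 d |

| run | time / h | product / % | substrate / % |
|---|---|---|---|
| eta | 6.00 | 5.2 | 9.4 |
| eta | 15.0 | 21.5 | 16.4 |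
| eta | 20.0 | 31.8 | 18.8 |
| eta | 30.0 | 52.4 | 22.5 |
| eta | 40.0 | 72.9 | 26.9 |
| eta | 50.0 | 86.9 | 13.7 |
| zeta | 3.00 | 1.7 | 6.3 |
| zeta | 5.00 | 3.8 | 8.7 |
| zeta | 8.00 | 7.8 | 11.6 |
| zeta | 10.0 | 11.6 | 13.4 |
| zeta | 15.0 | 21.5 | 16.2 |
| zeta | 25.0 | 42.1 | 21.1 |
| zeta | 40.0 | 73.1 | 27.3 |

(readings scatter by 0.3 percentage points)

- where most of what was charged as substrate, at 4.0 d is found (substrate / product)
- the largest share itself, whichever of these holds it, in percent of the substrate charged

- for product the crystals are counted in
- charges are per starting volume, the dose included; the dosed solution carries all of it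
- as a solid, counted per litre of solution: crystals
- what may be going on: substrate + free catalyst -> free catalyst + product; free catalyst -> spent catalyst; crystals <-> product
- percentages count the whole charge, also what has not yet gone in

Eta and zeta both show 21.5 % and 21.5 % of product at 15.0 h, although their charges differ. So I read the consumption of substrate as pseudo-first-order, with a constant k that follows [free catalyst]. The substrate curve of the flask, followed so far as eta, climbs under the feed, product passes it between 6.00 h and 15.0 h, and the knee comes at 40.0 h with 26.9 % of substrate.

After the knee nothing enters, so the fall to 13.7 % gives k = 0.0675 /h. Between 20.0 h and 30.0 h the product slope over the mean substrate gives 0.0998 /h, which is larger. Dilution accounts for a factor of 1.04, and I read the rest as free catalyst turning into spent catalyst at 0.0178 /h.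

Now I join the two ends. At the last reading the natural logarithm of the charge over the substrate is 1.99, and integrating the decaying k from there up to 4.0 d adds 1.94. The sum is 3.93 for the budget, the natural logarithm of the charge over the substrate left. So I expect 1.97 % of substrate and 98.0 % of product.

The forecast says product at 98.4 % against my 98.0 %, with a decay of 0.015 per hour where I read 0.0178 /h, and it adds: “A slower decay tail would leave somewhat more substrate”.

The flask gives product at 98.1 %, with 1.88 % of substrate, so its budget is 3.97 against my 3.93; free catalyst still stands at 18.4 % of its charge.

    substrate + free catalyst → free catalyst + product (k = 0.0160 /M/s)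
    free catalyst → spent catalyst (k = 4.90 × 10⁻⁶ /s)
    crystals ⇌ product, rate k3*(cs3 - [product]) while solid is left; crystals form when [product] > cs3 (solubility = 23.0 mM, k = 2.60 × 10⁻⁴ /s)

Scaling my budget by the catalyst charged gives the neighbour flask, charged with 1.7 mM, a rough budget of 2.30, an estimate of 10.0 % left; the neighbour flask holds 8.48 % of substrate at its end.

All runs are simulated with constants of no real substance; the scatter is artificial.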